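**Plan**

- Retrosynthesis: the last operations are removal of two benzyl ethers and adjustment of C2. The C4 ketone goes back to a C3=C4 enol ether, the C2–C1' bond to a benzopyrylium ion plus an arylboronate, and the C2–C3 and C3–C4 bonds of ring C to 4,6-dimethoxybenzofuran plus a one-carbon unit.
- Enabling feature: ring C is the furan ring of 4,6-dimethoxybenzofuran enlarged by one atom, C3, and that atom carries the 3-methoxy group, so chloro(methoxy)carbene supplies exactly the missing C3–OMe unit.
- Forward order: ring A is bought; the furan ring is closed on it (O-alkylation, cyclodehydration); carbene insertion expands it to ring C as a 2-ethoxy-2H-chromene; ring B is joined at C2 as an arylboronate; hydroboration–oxidation and alcohol oxidation install the C4 ketone.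
- Stereochemistry: the catalyst-controlled arylation sets C2 as S, and hydroboration anti to the aryl group relays this to C3 (R in the ketone). After debenzylation the 2'-OH lets C2 equilibrate by ring opening and reclosure to the more stable 2,3-trans isomer, so C3 is the permanent centre and C2 ends as R.

Key step: step 4

Assumption: the facial sense of the tartaric-acid-amide-catalysed arylation on a 3-methoxylated acetal cannot be predicted with confidence; the catalyst derived from L-tartaric acid is written, and its D-antipode is to be used if it proves to give the 2R chromene.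

**Route**

Step 1
Reactants: 1 3,5-dimethoxyphenol; 2 bromoacetaldehyde diethyl acetal
Product: 3 1-(2,2-diethoxyethoxy)-3,5-dimethoxybenzene
Conditions: K2CO3, KI (cat.), DMF, 110 °C
Reagents that add atoms: none
Why: Williamson ether synthesis, in which the phenoxide displaces the primary bromide while the acetal is inert to base.

Step 2
Reactants: 3 1-(2,2-diethoxyethoxy)-3,5-dimethoxybenzene
Product: 4 4,6-dimethoxybenzofuran
Conditions: Amberlyst-15, PhCl, 120 °C, EtOH distilled off
Reagents that add atoms: none
Why: Acid-catalysed cyclodehydration of an aryloxyacetaldehyde acetal (intramolecular Friedel–Crafts-type attack ortho to the ether oxygen, then loss of ethanol to aromatise), which should give a single regioisomer because the ring is symmetrical and the attacked position is activated by all three oxygen substituents.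

Step 3
Reactants: 5 O-methylisourea hydrochloride
Product: 6 3-chloro-3-methoxy-3H-diazirine
Conditions: aq NaOCl (NaCl-saturated), DMSO, pentane, 0–5 °C; pentane layer dried (CaCl2), kept at –20 °C as a dilute solution, never concentrated
Reagents that add atoms: sodium hypochlorite, [Na+].[O-]Cl
Why: Graham oxidation of an amidine-type salt with hypochlorite (N-chlorination, N–N bond closure and chloride transfer to carbon), the standard entry to 3-alkoxy-3-chlorodiazirines from O-alkylisouronium salts.

Step 4
Reactants: 4 4,6-dimethoxybenzofuran; 6 3-chloro-3-methoxy-3H-diazirine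
Product: 10 2-ethoxy-3,5,7-trimethoxy-2H-chromene (racemic), via chloro(methoxy)carbene 7 (not isolated), via cyclopropane adduct 8 (not isolated), via 3,5,7-trimethoxychromenylium chloride 9 (not isolated)
Conditions: 6 (3 equiv, pentane solution, in portions), CH2Cl2, 0 → 25 °C, dark, 4 h; then NaOEt, EtOH, –20 → 0 °C
Reagents that add atoms: sodium ethoxide, CC[O-].[Na+]
Why: Proposed new method: thermal loss of N2 from 6 releases the ambiphilic carbene 7, which acts as an electrophile toward the enol-ether-like C2=C3 bond of 4 and adds [2+1] to give 8; this alpha-chloro ether ionises readily (a stepwise path through the methoxy-stabilised cyclopropyl cation is open to both C1 epimers) and disrotatory two-electron opening, pushed by O1, breaks the former furan C2–C3 bond to give cation 9, which ethoxide captures at C2. The closest known reaction types are the dihalocarbene cyclopropanation and ring expansion of benzofurans to 3-halo-2-alkoxy-2H-chromenes and the chlorodiazirine one-carbon insertion into indoles and pyrroles, whereas chloro(methoxy)carbene has not been used for such an insertion. Ring C closes by ring expansion from five to six atoms: C2–C3 and C3–C4 are made in the cheletropic addition and the inserted carbon becomes C3 with its methoxy group already in place. No stereocentre of consequence is formed, because the acetal carbon of 10 is racemic and is ionised again in step 8. The step needs the carbene to choose the furan double bond over ring A, which the localised, electron-rich C2=C3 bond and the intact aromatic sextet of ring A should secure, and it needs the cation to survive until the quench, which O1 and the 5- and 7-methoxy groups (not the cross-conjugated 3-methoxy group) provide. Capture at C2 rather than C4 is expected because C4 lies between the 3- and 5-methoxy groups, and any 4-ethoxy isomer would return the same cation in step 8.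

Step 5
Reactants: 11 methoxyhydroquinone
Product: 12 1,4-bis(benzyloxy)-2-methoxybenzene
Conditions: BnBr, K2CO3, DMF, 60 °C, N2
Reagents that add atoms: benzyl bromide, BrCc1ccccc1
Why: Williamson benzylation of both phenols, run under nitrogen because the hydroquinone dianion is air-sensitive, gives ethers that survive organolithium, Lewis acid, borane and oxidant and are removed at the end under neutral conditions.

Step 6
Reactants: 12 1,4-bis(benzyloxy)-2-methoxybenzene
Product: 13 1,4-bis(benzyloxy)-2-bromo-5-methoxybenzene
Conditions: NBS, MeCN, 0 °C
Reagents that add atoms: N-bromosuccinimide, O=C1CCC(=O)N1Br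
Why: Electrophilic aromatic bromination, directed to the one position that is para to the methoxy group and ortho to a benzyloxy group (the other free positions are activated by a single ortho oxygen or are flanked on both sides), as in the bromination of 1,2,4-trialkoxybenzenes.

Step 7
Reactants: 13 1,4-bis(benzyloxy)-2-bromo-5-methoxybenzene
Product: 16 diethyl [2,5-bis(benzyloxy)-4-methoxyphenyl]boronate, via aryllithium 14 (not isolated), via lithium aryltriethoxyborate 15 (not isolated)
Conditions: n-BuLi, THF, –78 °C; B(OEt)3, –78 → 0 °C; Me3SiCl, 0 °C; filter (LiCl), evaporate, used crude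
Reagents that add atoms: triethyl borate, CCOB(OCC)OCC
Why: Bromine–lithium exchange, borylation with a trialkyl borate and release of the neutral boronic ester from the ate complex by silylation of one ethoxide, a non-protic quench that avoids protodeboronation of this electron-rich arene.

Step 8
Reactants: 10 2-ethoxy-3,5,7-trimethoxy-2H-chromene (racemic); 16 diethyl [2,5-bis(benzyloxy)-4-methoxyphenyl]boronate
Product: 17 (2S)-2-[2,5-bis(benzyloxy)-4-methoxyphenyl]-3,5,7-trimethoxy-2H-chromene
Conditions: (2R,3R)-4-(dibenzylamino)-2,3-dihydroxy-4-oxobutanoic acid (10 mol %), Yb(OTf)3 (10 mol %), EtOAc, –20 → 4 °C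
Reagents that add atoms: none
Why: Brønsted acid/Lewis acid-catalysed enantioselective addition of an aryl boronate to a 2-alkoxy-2H-chromene, in which the triflate salt re-ionises the acetal to the cation of 9 and the tartaric acid amide exchanges onto boron and delivers the aryl group to one face of C2 (catalyst control), C4 being shielded by the 3- and 5-methoxy groups; the non-oxidising Yb(OTf)3 is chosen to spare the electron-rich aryl group.

Step 9
Reactants: 17 (2S)-2-[2,5-bis(benzyloxy)-4-methoxyphenyl]-3,5,7-trimethoxy-2H-chromene
Product: 19 (2S,3S,4R)-2-[2,5-bis(benzyloxy)-4-methoxyphenyl]-3,5,7-trimethoxychroman-4-ol, via C4 alkylborane 18 (not isolated)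
Conditions: BH3·THF, THF, 0 °C; then 3 M NaOH, 30% H2O2, 0 °C
Reagents that add atoms: hydrogen peroxide, OO
Why: Hydroboration–oxidation of an enol ether, in which boron goes to C4 (beta to the methoxy group and the less substituted alkene carbon, the regiochemistry known for 3-substituted 2H-chromenes), H and B add syn to the face opposite the C2 aryl group so that C3–H is trans to the aryl group (3S) and oxidation with retention gives the 4R alcohol, and the minor C3 epimeric series, which would lead to the enantiomer of the target, is removed by chromatography here.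

Step 10
Reactants: 19 (2S,3S,4R)-2-[2,5-bis(benzyloxy)-4-methoxyphenyl]-3,5,7-trimethoxychroman-4-ol
Product: 20 (2S,3R)-2-[2,5-bis(benzyloxy)-4-methoxyphenyl]-3,5,7-trimethoxychroman-4-one (2,3-cis)
Conditions: Dess–Martin periodinane, pyridine, CH2Cl2, 0 → 25 °C
Reagents that add atoms: none
Why: Dess–Martin oxidation of the secondary benzylic alcohol under pyridine-buffered, non-enolising conditions converts C4 into the ketone without touching C2 or the C3–H bond, whose 2,3-cis arrangement must be kept (rapid filtration through neutral silica, no base).

Step 11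
Reactants: 20 (2S,3R)-2-[2,5-bis(benzyloxy)-4-methoxyphenyl]-3,5,7-trimethoxychroman-4-one (2,3-cis)
Product: 23 (2R,3R)-2-(2,5-dihydroxy-4-methoxyphenyl)-3,5,7-trimethoxychroman-4-one (target), via 2,3-cis phenol 21 (not isolated), via ring-opened ortho-quinone methide 22 (not isolated)
Conditions: H2 (1 atm), 10% Pd/C, EtOAc, 25 °C; filter under argon; then degassed MeOH–aq phosphate buffer (pH 7.5), 45 °C
Reagents that add atoms: none
Why: Hydrogenolysis of the two benzyl ethers gives 21, and once the catalyst is removed the free 2'-OH allows reversible opening of the C2–O1 bond to the ortho-quinone methide 22 and reclosure (the C2 epimerisation known for dihydroflavonols with a free ortho or para hydroxyl on ring B), which leaves C3 untouched and should funnel the 2,3-cis isomer into the more stable diequatorial 2,3-trans isomer, so that C2 becomes R under thermodynamic control by C3; residual 21 is separated and resubjected.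

**Compound list**

1 | 3,5-dimethoxyphenol | COc1cc(O)cc(OC)c1 | starting material
2 | bromoacetaldehyde diethyl acetal (2-bromo-1,1-diethoxyethane) | CCOC(CBr)OCC | starting material
3 | 1-(2,2-diethoxyethoxy)-3,5-dimethoxybenzene | CCOC(COc1cc(OC)cc(OC)c1)OCC | intermediate
4 | 4,6-dimethoxybenzofuran | COc1cc(OC)c2ccoc2c1 | intermediate
5 | O-methylisourea hydrochloride | COC(N)=N.Cl | starting material
6 | 3-chloro-3-methoxy-3H-diazirine | COC1(Cl)N=N1 | intermediate
7 | chloro(methoxy)carbene (formed in the flask) | CO[C]Cl | intermediate
8 | 1-chloro-1,4,6-trimethoxy-1a,6b-dihydro-1H-cyclopropa[b]benzofuran (racemic, cis-fused, both C1 epimers; formed in the flask) | COC1(Cl)C2Oc3cc(OC)cc(OC)c3C12 | intermediate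
9 | 3,5,7-trimethoxychromenylium chloride (formed in the flask) | COc1cc(OC)c2cc(OC)c[o+]c2c1.[Cl-] | intermediate
10 | 2-ethoxy-3,5,7-trimethoxy-2H-chromene (racemic) | CCOC1Oc2cc(OC)cc(OC)c2C=C1OC | intermediate
11 | methoxyhydroquinone (2-methoxybenzene-1,4-diol) | COc1cc(O)ccc1O | starting material
12 | 1,4-bis(benzyloxy)-2-methoxybenzene | COc1cc(OCc2ccccc2)ccc1OCc1ccccc1 | intermediate
13 | 1,4-bis(benzyloxy)-2-bromo-5-methoxybenzene | COc1cc(OCc2ccccc2)c(Br)cc1OCc1ccccc1 | intermediate
14 | [2,5-bis(benzyloxy)-4-methoxyphenyl]lithium (formed in the flask) | [Li]c1cc(OCc2ccccc2)c(OC)cc1OCc1ccccc1 | intermediate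
15 | lithium [2,5-bis(benzyloxy)-4-methoxyphenyl]triethoxyborate (formed in the flask) | [Li+].CCO[B-](OCC)(OCC)c1cc(OCc2ccccc2)c(OC)cc1OCc1ccccc1 | intermediate
16 | diethyl [2,5-bis(benzyloxy)-4-methoxyphenyl]boronate | CCOB(OCC)c1cc(OCc2ccccc2)c(OC)cc1OCc1ccccc1 | intermediate
17 | (2S)-2-[2,5-bis(benzyloxy)-4-methoxyphenyl]-3,5,7-trimethoxy-2H-chromene | COc1cc(OC)c2c(c1)O[C@@H](c1cc(OCc3ccccc3)c(OC)cc1OCc1ccccc1)C(OC)=C2 | intermediate
18 | [(2S,3S,4R)-2-[2,5-bis(benzyloxy)-4-methoxyphenyl]-3,5,7-trimethoxychroman-4-yl]borane (formed in the flask) | COc1cc(OC)c2c(c1)O[C@@H](c1cc(OCc3ccccc3)c(OC)cc1OCc1ccccc1)[C@@H](OC)[C@@H]2B | intermediate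
19 | (2S,3S,4R)-2-[2,5-bis(benzyloxy)-4-methoxyphenyl]-3,5,7-trimethoxychroman-4-ol (2,3-cis, 3,4-trans) | COc1cc(OC)c2c(c1)O[C@@H](c1cc(OCc3ccccc3)c(OC)cc1OCc1ccccc1)[C@@H](OC)[C@@H]2O | intermediate
20 | (2S,3R)-2-[2,5-bis(benzyloxy)-4-methoxyphenyl]-3,5,7-trimethoxychroman-4-one (2,3-cis) | COc1cc(OC)c2c(c1)O[C@@H](c1cc(OCc3ccccc3)c(OC)cc1OCc1ccccc1)[C@@H](OC)C2=O | intermediate
21 | (2S,3R)-2-(2,5-dihydroxy-4-methoxyphenyl)-3,5,7-trimethoxychroman-4-one (2,3-cis; formed in the flask) | COc1cc(OC)c2c(c1)O[C@@H](c1cc(O)c(OC)cc1O)[C@@H](OC)C2=O | intermediate
22 | (2R)-1-(2-hydroxy-4,6-dimethoxyphenyl)-3-(3-hydroxy-4-methoxy-6-oxocyclohexa-2,4-dien-1-ylidene)-2-methoxypropan-1-one (ring-opened ortho-quinone methide; formed in the flask) | COc1cc(O)c(C(=O)[C@H](OC)C=C2C=C(O)C(OC)=CC2=O)c(OC)c1 | intermediate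
23 | (2R,3R)-2-(2,5-dihydroxy-4-methoxyphenyl)-3,5,7-trimethoxychroman-4-one (2,3-trans) | COc1cc(OC)c2c(c1)O[C@H](c1cc(O)c(OC)cc1O)[C@@H](OC)C2=O | target

**Totals and risks**

Total steps: 11. Longest linear sequence: 7 steps (steps 1, 2, 4, 8, 9, 10, 11; the arm from methoxyhydroquinone through steps 5, 6, 7 and then 8 to 11 is equally long).

Steps most likely to fail:

1. Step 4. The stabilised carbene may react with itself or with its diazirine faster than it adds to the furan double bond. The cation formed may also be consumed by Friedel–Crafts attack on unreacted benzofuran or by further carbene before the ethoxide quench. The fallback uses known chemistry and sets out from 1. Ortho-formylation (MgCl2, Et3N, paraformaldehyde, MeCN, reflux) should give 2-hydroxy-4,6-dimethoxybenzaldehyde F1. Perkin condensation with methoxyacetic anhydride and sodium methoxyacetate should give 3,5,7-trimethoxy-2H-chromen-2-one F2. Reduction with i-Bu2AlH at –78 °C should give the lactol 3,5,7-trimethoxy-2H-chromen-2-ol F3, and acetalisation (EtOH, pyridinium p-toluenesulfonate) rejoins the route at 10.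

2. Step 8. Facial selectivity may be poor or aryl transfer slow because the 3-methoxy group crowds C2, and the electron-rich boronate may protodeboronate under the Lewis acid. The fallback sets out from 16, which is hydrolysed (H2O, THF) to [2,5-bis(benzyloxy)-4-methoxyphenyl]boronic acid F4. Nickel-catalysed cross-coupling of F4 with 10 (Ni(cod)2, zerovalent nickel, with a TADDOL-derived phosphonite ligand, dioxane/t-AmOH, 40 °C) then sets C2 through the ligand on an allyl-type nickel intermediate instead of through a chiral boronate, and rejoins the route at 17.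

3. Step 11. Ring opening and reclosure at C2 may be slow or incomplete, C3 may erode if the open form tautomerises to the chalcone, the hydroquinone ring B may oxidise in air, and the open form may be reduced if catalyst is carried over. The fallback sets out from 20 and epimerises C2 before deprotection. Catalytic CF3CO2H in CH2Cl2 at 0 °C should cause reversible heterolysis of the C2–O1 bond to a benzylic cation stabilised by the 4-methoxy and 2-benzyloxy groups of ring B, and reclosure to the trans ketone (2R,3R)-2-[2,5-bis(benzyloxy)-4-methoxyphenyl]-3,5,7-trimethoxychroman-4-one F5. Hydrogenolysis (H2, 10% Pd/C, EtOAc) then gives 23 directly.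

Further compounds
F1 | step 4 | 2-hydroxy-4,6-dimethoxybenzaldehyde | COc1cc(O)c(C=O)c(OC)c1
F2 | step 4 | 3,5,7-trimethoxy-2H-chromen-2-one | COc1cc(OC)c2cc(OC)c(=O)oc2c1
F3 | step 4 | 3,5,7-trimethoxy-2H-chromen-2-ol | COC1=Cc2c(OC)cc(OC)cc2OC1O
F4 | step 8 | [2,5-bis(benzyloxy)-4-methoxyphenyl]boronic acid | OB(O)c1cc(OCc2ccccc2)c(OC)cc1OCc1ccccc1
F5 | step 11 | (2R,3R)-2-[2,5-bis(benzyloxy)-4-methoxyphenyl]-3,5,7-trimethoxychroman-4-one | COc1cc(OC)c2c(c1)O[C@H](c1cc(OCc3ccccc3)c(OC)cc1OCc1ccccc1)[C@@H](OC)C2=O
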